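**Retrosynthetic overview**

1. Locants are those of the bicyclo[3.2.1]octane name of the target (C1 bridgehead CH, C2 and C8 ketones, C3(OMe)=C4, C5 allyl-bearing bridgehead, C6 CHMe, C7 CH-aryl) and are kept for the corresponding carbons of all intermediates. The C3 enol ether comes last, by O-methylation of a diosphenol made by oxidation at C3 of the saturated bicyclo[3.2.1]octane-2,8-dione 16.
2. Key disconnection: C1–C2 together with C7–aryl. In the five-membered ring C1–C7–C6–C5–C8 the C8 ketone carries the aryl group on its β-carbon C7 and the acyl carbon C2 on its α-carbon C1 (C1 is the CH between the C2 and C8 carbonyls). This is the retron of a conjugate addition to a cyclopent-2-enone whose enolate is acylated by an amide tethered to C5.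
3. Cyclopentenone 12 plus an aryl cuprate therefore gives 16 in one operation: the C7–aryl bond, closure of the six-membered ring C1–C2–C3–C4–C5–C8 (and with it the seven-membered ring and the bicycle), and the stereocentres C7 and C1.
4. Quaternary C5: Michael addition of a β-keto allyl ester to a Weinreb acrylamide, then palladium-catalysed decarboxylative allylation anti to the C6 methyl group. C6 comes from (R)-pulegone by Favorskii ring contraction and ozonolysis.
5. Ring order: the five-membered ring first (from pulegone), then the six- and seven-membered rings together in the key step.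

Key step: step 7

Remark: the target is taken exactly as drawn, which corresponds to (1S,5S,6R,7R)-7-(3,4-dimethoxyphenyl)-3-methoxy-6-methyl-5-(prop-2-en-1-yl)bicyclo[3.2.1]oct-3-ene-2,8-dione. Centres that are erased in a following step are left unspecified (C2 of 2, C1 of 3, C5 and C6 of 4, the carbinolamine carbon of 15, C3 of 18), and 9 is drawn as the expected major epimer.

**Route**

Step 1
Reactants: 1 (R)-(+)-pulegone
Product: 3 methyl pulegenate, via pulegone dibromide 2 (not isolated)
Conditions: Br2, Et2O, −10 °C; then NaOMe, MeOH, 65 °C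
Reagents that add atoms: sodium methoxide, [Na+].[O-]C
Why: Bromine adds across the tetrasubstituted enone double bond and methoxide then effects a Favorskii ring contraction of the α,β-dibromo ketone (cyclopropanone opening with expulsion of the second bromide restores the isopropylidene group), which leaves the remote (R)-methyl centre untouched.

Step 2
Reactants: 3 methyl pulegenate
Product: 5 methyl (1S,2R)-2-methyl-5-oxocyclopentane-1-carboxylate, via ozonide 4 (not isolated)
Conditions: O3, CH2Cl2, −78 °C; then Me2S, −78 to 23 °C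
Reagents that add atoms: ozone, [O-][O+]=O
Why: Ozonolysis with reductive work-up cleaves the electron-rich tetrasubstituted alkene to the ring ketone and acetone; the ester-bearing carbon of the resulting β-keto ester equilibrates to the trans isomer and is not a lasting stereocentre.

Step 3
Reactants: 5 methyl (1S,2R)-2-methyl-5-oxocyclopentane-1-carboxylate, 6 allyl alcohol
Product: 7 prop-2-en-1-yl (1S,2R)-2-methyl-5-oxocyclopentane-1-carboxylate
Conditions: DMAP (0.2 equiv), 4 Å molecular sieves, toluene, 110 °C
Reagents that add atoms: none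
Why: DMAP-assisted thermal transesterification of a β-keto ester, driven by removal of methanol on the sieves, installs the allyl ester that later delivers the allyl group of the target.

Step 4
Reactants: 7 prop-2-en-1-yl (1S,2R)-2-methyl-5-oxocyclopentane-1-carboxylate, 8 N-methoxy-N-methylprop-2-enamide
Product: 9 prop-2-en-1-yl (1R,2R)-1-{3-[methoxy(methyl)amino]-3-oxopropyl}-2-methyl-5-oxocyclopentane-1-carboxylate
Conditions: Cs2CO3 (0.2 equiv), MeCN, 40 °C
Reagents that add atoms: none
Why: Carbonate-catalysed Michael addition of the β-keto ester enolate to the acrylamide builds the C5–C4 bond and brings in C4, C3 and C2 as the Weinreb amide; the configuration of the new quaternary carbon is of no consequence because it becomes a planar enolate in step 5.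

Step 5
Reactants: 9 prop-2-en-1-yl (1R,2R)-1-{3-[methoxy(methyl)amino]-3-oxopropyl}-2-methyl-5-oxocyclopentane-1-carboxylate
Product: 10 N-methoxy-N-methyl-3-[(1S,2R)-2-methyl-5-oxo-1-(prop-2-en-1-yl)cyclopentyl]propanamide
Conditions: Pd(PPh3)4 (5 mol %), THF, 23 °C
Reagents that add atoms: none
Why: Tsuji decarboxylative allylation: zerovalent palladium ionizes the allyl ester, loss of CO2 gives the regiodefined C5 enolate paired with the allylpalladium cation, and C-allylation on the enolate face anti to the adjacent C6 methyl group should set the quaternary centre C5 with the allyl group trans and the amide chain cis to that methyl group.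

Step 6
Reactants: 10 N-methoxy-N-methyl-3-[(1S,2R)-2-methyl-5-oxo-1-(prop-2-en-1-yl)cyclopentyl]propanamide
Product: 12 N-methoxy-N-methyl-3-[(1S,5R)-5-methyl-2-oxo-1-(prop-2-en-1-yl)cyclopent-3-en-1-yl]propanamide, via silyl enol ether 11 (not isolated)
Conditions: Me3SiOTf, Et3N, CH2Cl2, 0 °C; then Pd(OAc)2 (1.05 equiv), MeCN, 23 °C
Reagents that add atoms: none
Why: Saegusa–Ito oxidation: soft enolization can only occur toward C1 because C5 is quaternary, and Pd(OAc)2 converts the silyl enol ether into the C1=C7 enone by β-hydride elimination under non-basic conditions that leave C5 and C6 untouched.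

Step 7
Reactants: 12 N-methoxy-N-methyl-3-[(1S,5R)-5-methyl-2-oxo-1-(prop-2-en-1-yl)cyclopent-3-en-1-yl]propanamide, 13 4-bromo-1,2-dimethoxybenzene (converted in the flask into lithium bis(3,4-dimethoxyphenyl)cuprate)
Product: 16 (1R,5S,6R,7R)-7-(3,4-dimethoxyphenyl)-6-methyl-5-(prop-2-en-1-yl)bicyclo[3.2.1]octane-2,8-dione, via lithium enolate 14 (not isolated), via tetrahedral lithium alkoxide 15 (not isolated)
Conditions: 13 (2.6 equiv), t-BuLi (5.2 equiv), THF, −78 °C; CuBr·SMe2 (1.3 equiv), −78 to −40 °C; then 12, −78 to 23 °C; aq NH4Cl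
Reagents that add atoms: none
Why: The diarylcuprate Ar2CuLi transfers one aryl group to C7 of the enone and leaves the lithium enolate 14 (C8–OLi, C8=C1), whose carbon C1 attacks the Weinreb amide carbonyl C2 that the C5 tether holds over the same ring face, to give the N,O-chelated tetrahedral lithium alkoxide 15, which collapses to the C2 ketone only on the ammonium chloride quench. The closest known reaction type is the tandem cuprate conjugate addition–intramolecular Claisen (Dieckmann-type) acylation, and the bridging C-acylation of the α'-carbon of a cyclopentanone by a three-carbon unit on its α-carbon is the ring closure of the α,α'-annulation of cyclopentanone enamines with acryloyl chloride. The six-membered ring C1–C2–C3–C4–C5–C8 closes in the 6-(enolendo)-exo-trig mode, and because C1 and C5 are already joined through C6–C7 the same bond closes the seven-membered ring C1–C2–C3–C4–C5–C6–C7 and so completes the bicyclo[3.2.1]octane. C7 is set by attack of the cuprate on the enone face anti to the adjacent C6 methyl group (the usual trans addition to 4-substituted cyclopent-2-enones), which is also the face away from the amide tether, and C1 is set by the tether, which can reach the enolate carbon only from the face on which it stands. The step needs 1,4-addition in preference to 1,2-addition and to attack on the amide, which the soft diarylcuprate at low temperature secures, C- in preference to O-acylation, which the amide secures because an O-adduct can only revert, and protection of the 1,3-diketone (whose central carbon C1 cannot enolize) from retro-Claisen cleavage, which is secured because no alkoxide is set free before the quench.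

Step 8
Reactants: 16 (1R,5S,6R,7R)-7-(3,4-dimethoxyphenyl)-6-methyl-5-(prop-2-en-1-yl)bicyclo[3.2.1]octane-2,8-dione
Product: 18 (1S,3RS,5R,6R,7R)-7-(3,4-dimethoxyphenyl)-3-hydroxy-6-methyl-5-(prop-2-en-1-yl)bicyclo[3.2.1]octane-2,8-dione, via potassium enolate 17 (not isolated)
Conditions: KN(SiMe3)2, THF, −78 °C; then 3-phenyl-2-(phenylsulfonyl)oxaziridine, −78 °C; AcOH
Reagents that add atoms: 3-phenyl-2-(phenylsulfonyl)oxaziridine (Davis reagent), O=S(=O)(c1ccccc1)N1OC1c1ccccc1
Why: Only C3 can be deprotonated (C1 is a bridgehead whose enolization would violate Bredt's rule and C5 is quaternary), and Davis oxidation of the potassium enolate gives the acyloin, whose new centre C3 is not controlled because it becomes sp2 in step 9.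

Step 9
Reactants: 18 (1S,3RS,5R,6R,7R)-7-(3,4-dimethoxyphenyl)-3-hydroxy-6-methyl-5-(prop-2-en-1-yl)bicyclo[3.2.1]octane-2,8-dione
Product: 20 (1S,5S,6R,7R)-7-(3,4-dimethoxyphenyl)-3-hydroxy-6-methyl-5-(prop-2-en-1-yl)bicyclo[3.2.1]oct-3-ene-2,8-dione, via trione 19 (not isolated)
Conditions: Dess–Martin periodinane, CH2Cl2, 23 °C
Reagents that add atoms: none
Why: Dess–Martin oxidation of the acyloin gives the 2,3-diketone, which can enolize only toward C4 (C1 is a bridgehead) and so should deliver the diosphenol with the C3=C4 double bond in the place the target requires.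

Step 10
Reactants: 20 (1S,5S,6R,7R)-7-(3,4-dimethoxyphenyl)-3-hydroxy-6-methyl-5-(prop-2-en-1-yl)bicyclo[3.2.1]oct-3-ene-2,8-dione
Product: 21 Kadsurenin D
Conditions: Me2SO4, K2CO3, acetone, 23 °C
Reagents that add atoms: dimethyl sulfate, COS(=O)(=O)OC
Why: O-Methylation of the acidic diosphenol with the hard electrophile dimethyl sulfate under mild carbonate conditions (Williamson-type enol etherification) should give the methyl enol ether without touching any stereocentre or exposing the 1,3-diketone to alkoxide.

**Compound list**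

1 | (R)-(+)-pulegone, (5R)-5-methyl-2-(propan-2-ylidene)cyclohexan-1-one | C[C@@H]1CCC(=C(C)C)C(=O)C1 | starting material
2 | pulegone dibromide, (5R)-2-bromo-2-(2-bromopropan-2-yl)-5-methylcyclohexan-1-one (C2 epimers) | C[C@@H]1CCC(Br)(C(C)(C)Br)C(=O)C1 | intermediate
3 | methyl pulegenate, methyl (5R)-5-methyl-2-(propan-2-ylidene)cyclopentane-1-carboxylate (C1 epimers) | C[C@@H]1CCC(=C(C)C)C1C(=O)OC | intermediate
4 | secondary ozonide of 3, methyl (7R)-3,3,7-trimethyl-1,2,4-trioxaspiro[4.4]nonane-6-carboxylate | C[C@@H]1CCC2(OOC(C)(C)O2)C1C(=O)OC | intermediate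
5 | methyl (1S,2R)-2-methyl-5-oxocyclopentane-1-carboxylate (trans) | C[C@@H]1CCC(=O)[C@H]1C(=O)OC | intermediate
6 | allyl alcohol, prop-2-en-1-ol | C=CCO | starting material
7 | prop-2-en-1-yl (1S,2R)-2-methyl-5-oxocyclopentane-1-carboxylate (trans) | C[C@@H]1CCC(=O)[C@H]1C(=O)OCC=C | intermediate
8 | N-methoxy-N-methylprop-2-enamide | C=CC(=O)N(C)OC | starting material
9 | prop-2-en-1-yl (1R,2R)-1-{3-[methoxy(methyl)amino]-3-oxopropyl}-2-methyl-5-oxocyclopentane-1-carboxylate (amide chain trans to methyl) | C[C@@H]1CCC(=O)[C@]1(CCC(=O)N(C)OC)C(=O)OCC=C | intermediate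
10 | N-methoxy-N-methyl-3-[(1S,2R)-2-methyl-5-oxo-1-(prop-2-en-1-yl)cyclopentyl]propanamide (allyl trans to methyl) | C[C@@H]1CCC(=O)[C@]1(CC=C)CCC(=O)N(C)OC | intermediate
11 | N-methoxy-N-methyl-3-[(1S,5R)-5-methyl-1-(prop-2-en-1-yl)-2-[(trimethylsilyl)oxy]cyclopent-2-en-1-yl]propanamide | C[C@@H]1CC=C(O[Si](C)(C)C)[C@]1(CC=C)CCC(=O)N(C)OC | intermediate
12 | N-methoxy-N-methyl-3-[(1S,5R)-5-methyl-2-oxo-1-(prop-2-en-1-yl)cyclopent-3-en-1-yl]propanamide | C[C@@H]1C=CC(=O)[C@]1(CC=C)CCC(=O)N(C)OC | intermediate
13 | 4-bromo-1,2-dimethoxybenzene | COc1ccc(Br)cc1OC | starting material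
14 | lithium enolate (C8–OLi, C8=C1) of the conjugate adduct; aryl trans to methyl and to the amide chain | [Li]OC1=C[C@H](c2ccc(OC)c(OC)c2)[C@@H](C)[C@@]1(CC=C)CCC(=O)N(C)OC | intermediate
15 | lithium alkoxide of the C2 N-methoxy-N-methyl hemiaminal of 16 | C=CC[C@]12CCC(O[Li])(N(C)OC)[C@H](C1=O)[C@H](c1ccc(OC)c(OC)c1)[C@H]2C | intermediate
16 | (1R,5S,6R,7R)-7-(3,4-dimethoxyphenyl)-6-methyl-5-(prop-2-en-1-yl)bicyclo[3.2.1]octane-2,8-dione (aryl exo, methyl endo) | C=CC[C@]12CCC(=O)[C@H](C1=O)[C@H](c1ccc(OC)c(OC)c1)[C@H]2C | intermediate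
17 | potassium C2(O)=C3 enolate of 16 | C=CC[C@]12CC=C(O[K])[C@H](C1=O)[C@H](c1ccc(OC)c(OC)c1)[C@H]2C | intermediate
18 | (1S,3RS,5R,6R,7R)-7-(3,4-dimethoxyphenyl)-3-hydroxy-6-methyl-5-(prop-2-en-1-yl)bicyclo[3.2.1]octane-2,8-dione | C=CC[C@]12CC(O)C(=O)[C@H](C1=O)[C@H](c1ccc(OC)c(OC)c1)[C@H]2C | intermediate
19 | (1S,5R,6R,7R)-7-(3,4-dimethoxyphenyl)-6-methyl-5-(prop-2-en-1-yl)bicyclo[3.2.1]octane-2,3,8-trione | C=CC[C@]12CC(=O)C(=O)[C@H](C1=O)[C@H](c1ccc(OC)c(OC)c1)[C@H]2C | intermediate
20 | (1S,5S,6R,7R)-7-(3,4-dimethoxyphenyl)-3-hydroxy-6-methyl-5-(prop-2-en-1-yl)bicyclo[3.2.1]oct-3-ene-2,8-dione (diosphenol) | C=CC[C@]12C=C(O)C(=O)[C@H](C1=O)[C@H](c1ccc(OC)c(OC)c1)[C@H]2C | intermediate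
21 | Kadsurenin D, (1S,5S,6R,7R)-7-(3,4-dimethoxyphenyl)-3-methoxy-6-methyl-5-(prop-2-en-1-yl)bicyclo[3.2.1]oct-3-ene-2,8-dione | C=CC[C@]12C=C(OC)C(=O)[C@H](C1=O)[C@H](c1ccc(OC)c(OC)c1)[C@H]2C | target

**Summary and risks**

Total step count: 10. Longest linear sequence: 10 steps (1 to 21); 6, 8 and 13 enter as purchased compounds.

Steps most likely to fail:

Step 7. The copper-containing lithium enolate aggregate may be protonated on quench before it has attacked the amide, or surplus aryl–metal species may add to the amide. The fallback separates the two events. Setting out from 12, rhodium-catalysed conjugate addition of (3,4-dimethoxyphenyl)boronic acid ([Rh(OH)(cod)]2, dioxane–water, 50 °C) should give, again anti to the C6 methyl group, the ketone N-methoxy-N-methyl-3-[(1S,2R,3S)-3-(3,4-dimethoxyphenyl)-2-methyl-5-oxo-1-(prop-2-en-1-yl)cyclopentyl]propanamide F1. Its only possible ketone enolate is then formed with LiN(SiMe3)2 in THF (−78 to 0 °C) and, free of copper, should close the ring to 15; quench gives 16, where the route is rejoined.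

Step 5. Facial selectivity in the C-allylation of the palladium-bound enolate may be poor, because only the neighbouring methyl group differentiates the two faces, or the enolate may be protonated in place of being allylated. The fallback sets the quaternary centre by classical alkylation and builds the side chain from the ester carbon.
- Setting out from 5, allylation with allyl bromide and K2CO3 in acetone should occur anti to the methyl group and give methyl (1R,2R)-2-methyl-5-oxo-1-(prop-2-en-1-yl)cyclopentane-1-carboxylate F2, in which the ester carbon (the future C4) is cis to the methyl group.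
- LiAlH4 reduces ester and ketone to the diol (1RS,2S,3R)-2-(hydroxymethyl)-3-methyl-2-(prop-2-en-1-yl)cyclopentan-1-ol F3.
- Double oxidation with Dess–Martin periodinane gives the keto aldehyde (1S,2R)-2-methyl-5-oxo-1-(prop-2-en-1-yl)cyclopentane-1-carbaldehyde F4.
- Wittig reaction of the aldehyde with methyl (triphenylphosphoranylidene)acetate gives the enoate methyl (2E)-3-[(1S,2R)-2-methyl-5-oxo-1-(prop-2-en-1-yl)cyclopentyl]prop-2-enoate F5.
- Conjugate reduction with [(Ph3P)CuH]6 should leave the ketone and the allyl group intact and give methyl 3-[(1S,2R)-2-methyl-5-oxo-1-(prop-2-en-1-yl)cyclopentyl]propanoate F6.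
- Aminolysis with Me2AlN(OMe)Me (from AlMe3 and N,O-dimethylhydroxylamine hydrochloride) comes back to the route at 10.

Step 8. Under the strongly basic enolization the strained 1,3-diketone may be opened by retro-Claisen attack of a base or of the alkoxide formed, or the enolate may add to the sulfonimine by-product. The fallback avoids the metal enolate. Setting out from 16, soft enolization (Me3SiOTf, Et3N, CH2Cl2, 0 °C) gives the silyl enol ether (1R,5R,6R,7R)-7-(3,4-dimethoxyphenyl)-6-methyl-5-(prop-2-en-1-yl)-2-[(trimethylsilyl)oxy]bicyclo[3.2.1]oct-2-en-8-one F7. Rubottom oxidation with dimethyldioxirane in acetone at −78 °C should epoxidize the electron-rich enol ether in preference to the allyl group, and mildly acidic work-up gives 18, where the route is rejoined.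

**Further compounds**

F1 | step 7 | N-methoxy-N-methyl-3-[(1S,2R,3S)-3-(3,4-dimethoxyphenyl)-2-methyl-5-oxo-1-(prop-2-en-1-yl)cyclopentyl]propanamide | C[C@@H]1[C@@H](c2ccc(OC)c(OC)c2)CC(=O)[C@]1(CC=C)CCC(=O)N(C)OC
F2 | step 5 | methyl (1R,2R)-2-methyl-5-oxo-1-(prop-2-en-1-yl)cyclopentane-1-carboxylate | C[C@@H]1CCC(=O)[C@]1(CC=C)C(=O)OC
F3 | step 5 | (1RS,2S,3R)-2-(hydroxymethyl)-3-methyl-2-(prop-2-en-1-yl)cyclopentan-1-ol | C[C@@H]1CCC(O)[C@]1(CC=C)CO
F4 | step 5 | (1S,2R)-2-methyl-5-oxo-1-(prop-2-en-1-yl)cyclopentane-1-carbaldehyde | C[C@@H]1CCC(=O)[C@]1(CC=C)C=O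
F5 | step 5 | methyl (2E)-3-[(1S,2R)-2-methyl-5-oxo-1-(prop-2-en-1-yl)cyclopentyl]prop-2-enoate | C[C@@H]1CCC(=O)[C@]1(CC=C)/C=C/C(=O)OC
F6 | step 5 | methyl 3-[(1S,2R)-2-methyl-5-oxo-1-(prop-2-en-1-yl)cyclopentyl]propanoate | C[C@@H]1CCC(=O)[C@]1(CC=C)CCC(=O)OC
F7 | step 8 | (1R,5R,6R,7R)-7-(3,4-dimethoxyphenyl)-6-methyl-5-(prop-2-en-1-yl)-2-[(trimethylsilyl)oxy]bicyclo[3.2.1]oct-2-en-8-one | C=CC[C@]12CC=C(O[Si](C)(C)C)[C@H](C1=O)[C@H](c1ccc(OC)c(OC)c1)[C@H]2C
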